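**Remark:** the target has no stereocentre. The only stereochemical element in the route is the (E) geometry of the dichlorovinyl ether, which is erased in step 7. Commercial 3-hydroxybenzyl alcohol is taken as the ring D building block.

## Retrosynthetic overview

- The target comes from macrocyclic ketone 23 by deoxygenation of the bridge carbonyl and cleavage of two methyl ethers.
- The strategy rests on ring B, a 1,4-disubstituted benzene inside the 18-membered ring: C-1 carries the bridge carbon towards ring A and C-4 carries the ether oxygen towards ring C. Four of its carbons are taken from C3–C6 of a 5-acyl-2-pyrone and the other two from an ethynyl ether on ring C, so ring B and the macrocycle open together to give 21.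
- 21 comes from a ring A benzylzinc reagent and coumaloyl chloride; the ethynyl ether comes from an (E)-1,2-dichlorovinyl ether made from isovanillin and trichloroethylene.
- The open chain A–O–D–CH2CH2–C comes from an SNAr reaction (ring D phenol with 2-fluoro-5-methoxybenzaldehyde) and a Wittig reaction followed by diimide reduction (ring D phosphonium salt with the ring C aldehyde).
- Ring order: rings A, C and D are bought; ring B and the 18-membered ring are formed last, in one operation.

Key step: step 11

## Route

Step 1
Reactants: 1 isovanillin; 2 trichloroethylene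
Product: 4 3-{[(E)-1,2-dichloroethenyl]oxy}-4-methoxybenzaldehyde, via dichloroacetylene 3 (not isolated)
Conditions: K2CO3, DMF, 70 °C
Reagents that add atoms: none
Why: Base-induced loss of HCl from trichloroethylene gives dichloroacetylene, and anti addition of the phenoxide and a proton across it (nucleophilic vinylation of a phenol) should give the (E)-dichlorovinyl ether while the aldehyde is untouched.

Step 2
Reactants: 5 3-hydroxybenzyl alcohol
Product: 6 (3-hydroxybenzyl)triphenylphosphonium bromide
Conditions: Ph3P·HBr, MeCN, reflux
Reagents that add atoms: triphenylphosphine hydrobromide, [PH+](c1ccccc1)(c1ccccc1)c1ccccc1.[Br-]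
Why: Acid-mediated substitution of the benzylic hydroxyl by triphenylphosphine (phosphonium salt formation from a benzylic alcohol) should leave the phenol free, since only the benzylic C–O bond is activated by HBr.

Step 3
Reactants: 6 (3-hydroxybenzyl)triphenylphosphonium bromide; 4 3-{[(E)-1,2-dichloroethenyl]oxy}-4-methoxybenzaldehyde
Product: 8 3-[2-(3-{[(E)-1,2-dichloroethenyl]oxy}-4-methoxyphenyl)ethenyl]phenol (E/Z mixture at the stilbene bond), via potassium phenoxide ylide 7 (not isolated)
Conditions: KOtBu (2.05 equiv), THF, 0 °C; then 4, 0 °C → rt; dilute HCl work-up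
Reagents that add atoms: none
Why: Wittig olefination with a semi-stabilised benzylic ylide should proceed cleanly because the second equivalent of base is consumed in ylide formation before the base-sensitive dichlorovinyl ether is added, and the E/Z mixture is of no consequence since the double bond is reduced next.

Step 4
Reactants: 8 3-[2-(3-{[(E)-1,2-dichloroethenyl]oxy}-4-methoxyphenyl)ethenyl]phenol
Product: 9 3-[2-(3-{[(E)-1,2-dichloroethenyl]oxy}-4-methoxyphenyl)ethyl]phenol
Conditions: TsNHNH2, NaOAc, THF/H2O, reflux
Reagents that add atoms: none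
Why: Diimide reduction transfers H2 in a concerted way to the 1,2-disubstituted stilbene bond, whereas the trisubstituted, dichlorinated enol ether double bond and the C–Cl bonds, which catalytic hydrogenation would attack, should not react.

Step 5
Reactants: 9 3-[2-(3-{[(E)-1,2-dichloroethenyl]oxy}-4-methoxyphenyl)ethyl]phenol; 10 2-fluoro-5-methoxybenzaldehyde
Product: 11 2-{3-[2-(3-{[(E)-1,2-dichloroethenyl]oxy}-4-methoxyphenyl)ethyl]phenoxy}-5-methoxybenzaldehyde
Conditions: K2CO3, DMF, 120 °C
Reagents that add atoms: none
Why: Nucleophilic aromatic substitution (SNAr) of the fluoride activated by the ortho formyl group by the ring D phenoxide should give the A–O–D diaryl ether with the methoxy group para to the new ether oxygen.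

Step 6
Reactants: 11 2-{3-[2-(3-{[(E)-1,2-dichloroethenyl]oxy}-4-methoxyphenyl)ethyl]phenoxy}-5-methoxybenzaldehyde
Product: 12 (2-{3-[2-(3-{[(E)-1,2-dichloroethenyl]oxy}-4-methoxyphenyl)ethyl]phenoxy}-5-methoxyphenyl)methanol
Conditions: NaBH4, MeOH/THF, 0 °C
Reagents that add atoms: none
Why: Borohydride reduction of the aryl aldehyde to the benzylic alcohol is chemoselective, the dichlorovinyl ether and the diaryl ether being inert to NaBH4.

Step 7
Reactants: 12 (2-{3-[2-(3-{[(E)-1,2-dichloroethenyl]oxy}-4-methoxyphenyl)ethyl]phenoxy}-5-methoxyphenyl)methanol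
Product: 15 (2-{3-[2-(3-ethynyloxy-4-methoxyphenyl)ethyl]phenoxy}-5-methoxyphenyl)methanol, via chloroethynyl ether lithium alkoxide 13 (not isolated), via dilithiated ynol ether 14 (not isolated)
Conditions: n-BuLi (3.3 equiv), THF, −78 → −40 °C; then MeOH, −78 °C
Reagents that add atoms: none
Why: After the first equivalent has deprotonated the alcohol, the known conversion of aryl 1,2-dichlorovinyl ethers into ynol ethers takes place (vinyl deprotonation with loss of LiCl, then chlorine–lithium exchange), and protonation of the lithium acetylide at low temperature should give the terminal aryl ethynyl ether.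

Step 8
Reactants: 15 (2-{3-[2-(3-ethynyloxy-4-methoxyphenyl)ethyl]phenoxy}-5-methoxyphenyl)methanol
Product: 17 2-(chloromethyl)-1-{3-[2-(3-ethynyloxy-4-methoxyphenyl)ethyl]phenoxy}-4-methoxybenzene, via benzylic mesylate 16 (not isolated)
Conditions: MsCl, LiCl, 2,4,6-collidine, DMF, 0 °C
Reagents that add atoms: lithium chloride, [Li+].[Cl-]
Why: Mesylation followed by in situ chloride displacement (Collington–Meyers conditions) converts the benzylic alcohol into the chloride in a collidine-buffered medium that should not protonate the acid-sensitive ynol ether.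

Step 9
Reactants: 18 coumalic acid
Product: 19 coumaloyl chloride (2-oxo-2H-pyran-5-carbonyl chloride)
Conditions: SOCl2, reflux; excess reagent removed in vacuo
Reagents that add atoms: thionyl chloride, ClS(Cl)=O
Why: Acid chloride formation with thionyl chloride is the established preparation of this compound, and the 2-pyrone ring is stable to the acidic, non-nucleophilic medium.

Step 10
Reactants: 17 2-(chloromethyl)-1-{3-[2-(3-ethynyloxy-4-methoxyphenyl)ethyl]phenoxy}-4-methoxybenzene; 19 coumaloyl chloride
Product: 21 5-[(2-{3-[2-(3-ethynyloxy-4-methoxyphenyl)ethyl]phenoxy}-5-methoxyphenyl)acetyl]-2H-pyran-2-one, via benzylzinc chloride 20 (not isolated)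
Conditions: Zn dust, LiCl, THF, 25 °C; then added to 19, Pd(PPh3)4 (5 mol%), THF, 0 °C → rt
Reagents that add atoms: none
Why: LiCl-promoted zinc insertion into the benzylic chloride followed by Negishi acylation catalysed by zerovalent palladium should give the benzyl ketone, because a benzylzinc chloride is too weakly basic and nucleophilic to attack the alkyne C–H, the pyrone or the product ketone, and inverse addition keeps the acid chloride in excess.

Step 11
Reactants: 21 5-[(2-{3-[2-(3-ethynyloxy-4-methoxyphenyl)ethyl]phenoxy}-5-methoxyphenyl)acetyl]-2H-pyran-2-one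
Product: 23 di-O-methyl macrocyclic ketone (C=O on the bridge carbon next to ring B), via bridged bicyclic lactone 22 (not isolated)
Conditions: PhMe, BHT (cat.), 110 °C, syringe-pump addition over 12 h to 1 mM final concentration
Reagents that add atoms: none
Why: Proposed new method: the electron-poor 5-acyl-2-pyrone (diene C3–C6) and the electron-rich aryloxyacetylene should combine in an asynchronous inverse-electron-demand [4+2] cycloaddition, the nucleophilic terminal alkyne carbon bonding first to the electrophilic pyrone C6 and the oxygen-bearing alkyne carbon then bonding to C3, after which the bridged lactone 22 expels CO2 by retro-[4+2] and delivers benzene ring B directly at the aromatic oxidation level. The closest known reaction types are the intermolecular cycloaddition–decarboxylation of coumalate esters with enol ethers, ketene acetals and ynamines, which gives para-substituted benzoates, and intramolecular pyrone–alkyne cycloadditions that close cyclophanes; an aryl ynol ether as the two-carbon partner combined with closure of an 18-membered ring is not precedented. The 18-membered ring is closed by the first C–C bond (C6 to the terminal alkyne carbon), the 14-atom tether running from the acyl carbon on C5 to the ynol ether oxygen, and the six-membered ring B is closed by the second C–C bond (C3 to the oxygen-bearing carbon) and aromatised by loss of CO2. No stereocentre remains in 23, since the two bridgehead centres of 22 are destroyed on CO2 loss. The step needs para over meta orientation, which the matched polarity secures: C6 is the acceptor terminus activated by both the ring carbonyl and the 5-acyl group, and the alkyne CH is the nucleophilic carbon of the ynol ether, so the acyl and aryloxy groups end up 1,4. It also needs ring closure over oligomerisation, which slow addition to millimolar concentration secures, the tether being long enough to span the para positions of the boat-shaped adduct without strain.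

Step 12
Reactants: 23 di-O-methyl macrocyclic ketone
Product: 25 di-O-methyl ether of the target macrocycle, via benzylic carbinol 24 (not isolated)
Conditions: Et3SiH (6 equiv), TFA, CH2Cl2, 0 → 40 °C
Reagents that add atoms: none
Why: Ionic hydrogenation should reduce the aryl ketone to methylene, because the protonated ketone and then the benzylic cation formed from carbinol 24, which is stabilised by the para-aryloxy group of ring B, each accept hydride from the silane, while aryl ethers are inert.

Step 13
Reactants: 25 di-O-methyl ether of the target macrocycle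
Product: 27 target macrocyclic bis(bibenzyl) diphenol (CNP0135015.0), via bis(dibromoboryl) ether 26 (not isolated)
Conditions: BBr3, CH2Cl2, −78 °C → rt; then H2O
Reagents that add atoms: none
Why: Lewis-acid cleavage of aryl methyl ethers by BBr3 (bromide attack on the O-methyl of the boron-complexed ether) should free both phenols on hydrolysis, while the two diaryl ether bonds, which have no alkyl carbon open to bromide, stay intact.

## Compound list

1 | isovanillin (3-hydroxy-4-methoxybenzaldehyde) | COc1ccc(C=O)cc1O | starting material
2 | trichloroethylene | ClC=C(Cl)Cl | starting material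
3 | dichloroacetylene | ClC#CCl | intermediate (not isolated)
4 | 3-{[(E)-1,2-dichloroethenyl]oxy}-4-methoxybenzaldehyde | COc1ccc(C=O)cc1O/C(Cl)=C\Cl | intermediate
5 | 3-hydroxybenzyl alcohol | OCc1cccc(O)c1 | starting material
6 | (3-hydroxybenzyl)triphenylphosphonium bromide | Oc1cccc(C[P+](c2ccccc2)(c2ccccc2)c2ccccc2)c1.[Br-] | intermediate
7 | potassium phenoxide ylide derived from 6 | [K+].[O-]c1cccc(C=P(c2ccccc2)(c2ccccc2)c2ccccc2)c1 | intermediate (not isolated)
8 | 3-[2-(3-{[(E)-1,2-dichloroethenyl]oxy}-4-methoxyphenyl)ethenyl]phenol, E/Z mixture at the stilbene bond | COc1ccc(C=Cc2cccc(O)c2)cc1O/C(Cl)=C\Cl | intermediate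
9 | 3-[2-(3-{[(E)-1,2-dichloroethenyl]oxy}-4-methoxyphenyl)ethyl]phenol | COc1ccc(CCc2cccc(O)c2)cc1O/C(Cl)=C\Cl | intermediate
10 | 2-fluoro-5-methoxybenzaldehyde | COc1ccc(F)c(C=O)c1 | starting material
11 | 2-{3-[2-(3-{[(E)-1,2-dichloroethenyl]oxy}-4-methoxyphenyl)ethyl]phenoxy}-5-methoxybenzaldehyde | COc1ccc(Oc2cccc(CCc3ccc(OC)c(O/C(Cl)=C\Cl)c3)c2)c(C=O)c1 | intermediate
12 | (2-{3-[2-(3-{[(E)-1,2-dichloroethenyl]oxy}-4-methoxyphenyl)ethyl]phenoxy}-5-methoxyphenyl)methanol | COc1ccc(Oc2cccc(CCc3ccc(OC)c(O/C(Cl)=C\Cl)c3)c2)c(CO)c1 | intermediate
13 | lithium alkoxide of the chloroethynyl ether | [Li+].[O-]Cc1cc(OC)ccc1Oc1cccc(CCc2ccc(OC)c(OC#CCl)c2)c1 | intermediate (not isolated)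
14 | dilithiated ynol ether (lithium acetylide, lithium alkoxide) | [Li+].[Li+].[O-]Cc1cc(OC)ccc1Oc1cccc(CCc2ccc(OC)c(OC#[C-])c2)c1 | intermediate (not isolated)
15 | (2-{3-[2-(3-ethynyloxy-4-methoxyphenyl)ethyl]phenoxy}-5-methoxyphenyl)methanol | COc1ccc(Oc2cccc(CCc3ccc(OC)c(OC#C)c3)c2)c(CO)c1 | intermediate
16 | benzylic mesylate of 15 | COc1ccc(Oc2cccc(CCc3ccc(OC)c(OC#C)c3)c2)c(COS(C)(=O)=O)c1 | intermediate (not isolated)
17 | 2-(chloromethyl)-1-{3-[2-(3-ethynyloxy-4-methoxyphenyl)ethyl]phenoxy}-4-methoxybenzene | COc1ccc(Oc2cccc(CCc3ccc(OC)c(OC#C)c3)c2)c(CCl)c1 | intermediate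
18 | coumalic acid (2-oxo-2H-pyran-5-carboxylic acid) | OC(=O)c1ccc(=O)oc1 | starting material
19 | coumaloyl chloride (2-oxo-2H-pyran-5-carbonyl chloride) | ClC(=O)c1ccc(=O)oc1 | intermediate
20 | benzylzinc chloride derived from 17 | COc1ccc(Oc2cccc(CCc3ccc(OC)c(OC#C)c3)c2)c(C[Zn]Cl)c1 | intermediate (not isolated)
21 | 5-[(2-{3-[2-(3-ethynyloxy-4-methoxyphenyl)ethyl]phenoxy}-5-methoxyphenyl)acetyl]-2H-pyran-2-one | O=c1ccc(co1)C(=O)Cc1cc(OC)ccc1Oc1cccc(c1)CCc1ccc(OC)c(c1)OC#C | intermediate (key-step precursor)
22 | bridged 2-oxabicyclo[2.2.2]octa-5,7-dien-3-one cycloadduct inside the macrocycle, racemic (one enantiomer drawn) | COc1ccc2c(c1)CC(=O)C1=C[C@H]3C(=O)O[C@@H]1C=C3Oc1cc(ccc1OC)CCc1cccc(c1)O2 | intermediate (not isolated)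
23 | di-O-methyl macrocyclic ketone, C=O on the bridge carbon attached to ring B | COc1ccc2c(c1)CC(=O)c1ccc(cc1)Oc1cc(ccc1OC)CCc1cccc(c1)O2 | intermediate (key-step product)
24 | benzylic carbinol of the macrocycle, racemic | COc1ccc2c(c1)CC(O)c1ccc(cc1)Oc1cc(ccc1OC)CCc1cccc(c1)O2 | intermediate (not isolated)
25 | di-O-methyl ether of the target macrocycle | COc1ccc2c(c1)CCc1ccc(cc1)Oc1cc(ccc1OC)CCc1cccc(c1)O2 | intermediate
26 | bis(dibromoboryl) ether of the target | BrB(Br)Oc1ccc2c(c1)CCc1ccc(cc1)Oc1cc(ccc1OB(Br)Br)CCc1cccc(c1)O2 | intermediate (not isolated)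
27 | target macrocyclic bis(bibenzyl) diphenol, CNP0135015.0 | Oc1ccc2c(c1)CCc1ccc(cc1)Oc1cc(ccc1O)CCc1cccc(c1)O2 | target

## Step count

Total: 13 steps. Longest linear sequence: 11 steps (steps 1, 3, 4, 5, 6, 7, 8, 10, 11, 12, 13 from isovanillin); steps 2 and 9 are side branches.

## Steps most likely to fail and fallbacks

**1. Step 11 (proposed new method).** The tethered ynol ether may react between molecules faster than within one, giving oligomers. It may also decompose thermally before the cycloaddition occurs, or the chain may fail to fold the alkyne over the pyrone face in the orientation that leads to the para product.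

Fallback by known chemistry, setting out from 15 and returning at 25: ring B is brought in as a bought benzene ring and the macrocycle is closed by an intramolecular Wittig reaction, as is established for macrocyclic bis(bibenzyls).
- Acid-catalysed hydration of the ynol ether of 15 (TsOH cat., wet THF) should give the aryl acetate F1.
- Methanolysis (K2CO3, MeOH) should free the ring C phenol to give (2-{3-[2-(3-hydroxy-4-methoxyphenyl)ethyl]phenoxy}-5-methoxyphenyl)methanol F2.
- SNAr of the phenoxide on 4-fluorobenzaldehyde (K2CO3, DMF, 110 °C) should give the ring B aldehyde F3; the benzylic alcohol is not deprotonated by carbonate.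
- Ph3P·HBr in refluxing MeCN should convert the benzylic alcohol into the phosphonium bromide F4.
- Slow addition of F4 to NaOMe in CH2Cl2/MeOH at high dilution should close the ring to the macrocyclic stilbene F5 (E/Z mixture).
- Hydrogenation (H2, Pd/C, EtOAc) should give 25.

**2. Step 10.** The benzylzinc reagent may be quenched by proton transfer from the terminal alkyne C–H. Zinc or palladium species may add to the ynol ether, or the organometallic may attack the pyrone or enolise the product ketone.

Fallback setting out from 12 and returning at 21: the alkyne C–H is masked as C–SiMe3 through the organometallic steps.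
- 12 is treated with n-BuLi as in step 7 (via 13 and 14), and the dianion is quenched with Me3SiCl to give the O,C-bis(trimethylsilyl) compound F6.
- Work-up with dilute citric acid in MeOH should cleave only the O–Si bond to give the C-silylated ynol ether alcohol F7.
- MsCl, LiCl and collidine in DMF should give, via the mesylate F8, the benzylic chloride F9.
- Zinc insertion (Zn, LiCl, THF) should give the benzylzinc chloride F10.
- Acylation with 19 under Pd(PPh3)4 catalysis should give the silyl-capped acylpyrone F11.
- Buffered fluoride (TBAF, AcOH, THF, −78 °C) should remove the alkynyl silyl group and give 21.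

**3. Step 5.** Substitution at the fluoroarene, which is deactivated by the para methoxy group, may be slow, and at the temperature needed the phenoxide may attack the dichlorovinyl ether or the aldehyde may degrade.

Fallback setting out from 9 and returning at 11: the diaryl ether is made by oxidative copper coupling in place of SNAr. Chan–Lam coupling of phenol 9 with commercial (2-formyl-4-methoxyphenyl)boronic acid (Cu(OAc)2, divalent copper, pyridine, 4 Å molecular sieves, CH2Cl2, air, rt) should give 11 at room temperature. This fallback makes no new compound (F0).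

## Further compounds

F1 | step 11 | 5-[2-(3-{2-(hydroxymethyl)-4-methoxyphenoxy}phenyl)ethyl]-2-methoxyphenyl acetate | COc1ccc(Oc2cccc(CCc3ccc(OC)c(OC(C)=O)c3)c2)c(CO)c1
F2 | step 11 | (2-{3-[2-(3-hydroxy-4-methoxyphenyl)ethyl]phenoxy}-5-methoxyphenyl)methanol | COc1ccc(Oc2cccc(CCc3ccc(OC)c(O)c3)c2)c(CO)c1
F3 | step 11 | 4-{5-[2-(3-{2-(hydroxymethyl)-4-methoxyphenoxy}phenyl)ethyl]-2-methoxyphenoxy}benzaldehyde | COc1ccc(Oc2cccc(CCc3ccc(OC)c(Oc4ccc(C=O)cc4)c3)c2)c(CO)c1
F4 | step 11 | ring A benzyltriphenylphosphonium bromide bearing the ring B aldehyde | COc1ccc(Oc2cccc(CCc3ccc(OC)c(Oc4ccc(C=O)cc4)c3)c2)c(C[P+](c5ccccc5)(c6ccccc6)c7ccccc7)c1.[Br-]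
F5 | step 11 | di-O-methyl macrocyclic stilbene (E/Z mixture at the A–B bridge) | COc1ccc2c(c1)C=Cc1ccc(cc1)Oc1cc(ccc1OC)CCc1cccc(c1)O2
F6 | step 10 | O,C-bis(trimethylsilyl) derivative of 15 | COc1ccc(Oc2cccc(CCc3ccc(OC)c(OC#C[Si](C)(C)C)c3)c2)c(CO[Si](C)(C)C)c1
F7 | step 10 | [5-methoxy-2-(3-{2-[4-methoxy-3-(trimethylsilylethynyloxy)phenyl]ethyl}phenoxy)phenyl]methanol | COc1ccc(Oc2cccc(CCc3ccc(OC)c(OC#C[Si](C)(C)C)c3)c2)c(CO)c1
F8 | step 10 | benzylic mesylate of F7 | COc1ccc(Oc2cccc(CCc3ccc(OC)c(OC#C[Si](C)(C)C)c3)c2)c(COS(C)(=O)=O)c1
F9 | step 10 | benzylic chloride of F7 | COc1ccc(Oc2cccc(CCc3ccc(OC)c(OC#C[Si](C)(C)C)c3)c2)c(CCl)c1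
F10 | step 10 | benzylzinc chloride derived from F9 | COc1ccc(Oc2cccc(CCc3ccc(OC)c(OC#C[Si](C)(C)C)c3)c2)c(C[Zn]Cl)c1
F11 | step 10 | C-trimethylsilyl derivative of 21 | O=c1ccc(co1)C(=O)Cc1cc(OC)ccc1Oc1cccc(c1)CCc1ccc(OC)c(c1)OC#C[Si](C)(C)C
F0 | step 5 | none | none
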